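Remarks on conventions and assumptions: the locants of 33 (O2, C1, C3 to C8a in the bicycle, C9 to C15 in the side chain) are used for the corresponding atoms of every intermediate. Ep stands for the (2R,3S)-3-[(2E,4R,5S)-5-(tert-butyldimethylsilyloxy)-4-methylhex-2-en-2-yl]-2-methyloxiran-2-yl group. (R)-Lactic acid 22 is assumed to be bought as such, and the amide bases as commercial solutions.

## Analysis of the target

Pestaphilone D (33) is an azaphilone: a pyran ring (O2, C1, C8a, C4a, C4, C3) fused along C4a–C8a to a cyclohexenone ring A (C4a, C5, C6, C7, C8, C8a). The C6 carbonyl is a doubly vinylogous ester of O2 through C5=C4a and C4=C3, and C8a=C1–O2 is a second enol ether arm. Ring A carries the tertiary alcohol C7 (S, with a methyl group) and the secondary alcohol C8 (R); the two hydroxyls are trans on the ring. C3 bears the chain C9–C15 with a trisubstituted epoxide (C9 R, C10 S, pyran and C11 trans), an E-alkene C11=C12 and an anti methyl/hydroxyl pair C13 (R), C14 (S). The ring A pair and the four side-chain centres are too far apart to control one another, so each set needs its own source of chirality. Sensitive points are the allylic epoxide (opened by acids, Lewis acids and zerovalent palladium), the pyran (C1 takes up amines and other nucleophiles), the α-ketol at C6/C7, and the C8 carbinol, which ionises easily next to the enol ether. The difficulty is to build a non-aromatic, fully oxygenated ring A with a quaternary C7 beside C8, without a phenol oxidation and under conditions the epoxide tolerates. The handle is that C6(=O)–C7(OH)(CH3) is lactic acid substituted at its α-carbon, and C5 is the exocyclic carbon of a 4-methylene-4H-pyran whose ring carbon is C4a; the C5–C6 bond is then the acylation of a strongly nucleophilic carbon by a lactate acyl group.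

## Retrosynthetic reasoning

33 from 32. Only the O–Si bonds at O8 and O14 are cut. Both hydroxyls stay masked until the end, so that O8 cannot act as an acyl acceptor during ring closure and O14 survives the organometallic steps. The forward step has to remove both silyl groups near neutrality.

32 from 29. The C5–C6 bond is cut. It is the one ring A bond that joins a carbon nucleophilic without added base (C5 of the methylenepyran in 29) to a carbonyl that can be supplied as an activated acyl group of fixed configuration (the dioxolanone). Cutting C4a–C5 or C8–C8a instead would need Lewis acid activation of a pyranone or a conjugate-addition catalyst, and both endanger the epoxide. The cut gains ring A, the dienone chromophore and the free C7 hydroxyl in one operation, with 23 as the only by-product. The forward reaction must be a C-acylation at C5 under neutral conditions.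

29 from 21 and 25, through 26, 27 and 28. The C7–C8 bond is cut between the quaternary C7, placed on the enolate 25 of dioxolanone 24, and the aldehyde carbon C8 of 21. This puts C7 on the partner whose two faces are told apart by the tert-butyl group, and it installs the activated lactone needed later. The aldol is not relied on for C8: the tert-butyl group differentiates the faces of 25, not those of 21, and the chair transition state with the pyranyl group turned away from the dioxolanone would give the C8 epimer of what is needed. Therefore the adducts 26 are oxidised to ketone 27, the C8 hydrogen is brought in as hydride (28), and O8 is silylated (29).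

24 from 22 and 23. The two acetal C–O bonds are cut. The acetal centre stores the configuration of 22 while C7 is planar in 25, and it makes the lactone an acylal, reactive enough to acylate carbon.

21 from 18, through 20. The C4a=C5 bond is cut back to the pyranone carbonyl of 18 and a methyl nucleophile, and C8 is taken back from aldehyde to alcohol. The methylene has to be introduced while C8 is an alcohol, because a methyl organometallic would not spare an aldehyde or the lactone.

18 from 17. The C8–C8a bond is cut. C8a is the α-carbon of an enone whose β-carbon C1 is unsubstituted, so a Morita–Baylis–Hillman reaction with a one-carbon electrophile can attach C8 without a halogen or palladium, which the allylic epoxide would not survive.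

17 from 12 and 13, through 14, 15 and 16. The pyranone is opened at O2–C1 and at C3–C4. The forward sequence is an aldol of enolate 14 with the non-enolisable aldehyde 12, oxidation to the diketone 16 and ring closure with loss of methanol. The ring is built late, on the finished side chain, so that no coupling has to be done next to the epoxide.

12 from 10, through 11. The two epoxide C–O bonds are cut. The C9=C10 alkene of 10 carries the primary hydroxyl that later becomes C3, so a Sharpless asymmetric epoxidation sets C9 and C10 and leaves C11=C12 alone.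

10 from 5, through 7 and 9. C11=C12 and C9=C10 are cut in turn. Two Wittig reactions with the stabilised ylides 6 and 8 give both trisubstituted alkenes with E geometry.

5 from 1, through 3 and 4. The C13–CH3 bond is cut. Alkylation of dianion 2 sets C13 anti to C14, which comes from 1.

## Alternatives that were turned down

Alternative 1: Ring A is traced back to a benzene ring. The keto-aldehyde A2 is hydroxylated at C7 by a flavin-dependent monooxygenase of the AzaH family (O2, NADPH recycling); the dearomatised product closes the pyran by condensation of the C3 ketone oxygen with the C1 aldehyde, giving the 8-oxo azaphilone A1.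
- For: A2 is a flat arene made by ordinary aromatic chemistry. One step creates C7 under catalyst control and the whole chromophore, without protecting groups on ring A. On step count this is clearly the stronger plan.
- Against: A1 is one oxidation level too high at C8, so a reduction must distinguish C8 from C6 and give the trans-diol. The enzyme must accept a substrate whose acyl chain is a bulky, electrophilic epoxy ketone. The sense at C7 depends on which enzyme family is used. A2 has a benzylic ketone next to the epoxide, which is hard to carry.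
- Comparison: the chosen route is longer, but it takes C7 from the chiral pool with a predictable sense, has C8 at the alcohol level before ring closure, and does not depend on the substrate scope of an enzyme.

Alternative 2: The C8–C8a bond is cut. In the 4-acylmethylene-4H-pyran aldehyde A4, 1,4-diazabicyclo[2.2.2]octane or PMe3 adds to C1, the dienolate attacks the tethered C8 aldehyde through C8a, and the catalyst leaves, giving A3.
- For: A4 is a push–pull vinylogous ester and far more stable than the methylenepyrans 20 to 29. The step is catalytic and creates C8 with its hydroxyl free. On stability of intermediates it is stronger.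
- Against: the catalyst has to add to the far end of a cross-conjugated system in competition with attack on a very electrophilic α-silyloxy aldehyde. Phosphines open allylic epoxides. C8 would be set by 1,2-induction from the quaternary C7 in a cyclisation with no reliable model. A4 itself has to be made by acylating a methylenepyran with a lactate-derived acyl donor, so the reactivity of the chosen key step is needed anyway, only intermolecularly.
- Comparison: the chosen route sets C8 by a hydride addition that can be repeated and reversed, and uses the acylation directly for ring closure.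

Alternative 3: The C4a=C5 bond is cut. In pyranone A6, Me3SiOSO2CF3 and 2,6-lutidine turn the C6 methyl ketone into a silyl enol ether and the pyranone into a 4-silyloxypyrylium ion; C5 adds to C4a and silanol is lost, giving A5.
- For: A6 is a robust pyranone and no methylenepyran is ever handled. The C7/C8 pair could be made by the same lactate aldol, and the methyl ketone by opening the dioxolanone with a methyl nucleophile. Before the key step this plan is at least as short and its intermediates are sturdier.
- Against: a silyl triflate is a strong Lewis acid and the allylic epoxide should not survive it, which is decisive for this target. Silyloxypyrylium ions usually take nucleophiles next to oxygen, here at C1, which would close a five-membered ring. Elimination of silanol has to outrun reversal of the addition.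
- Comparison: the chosen route reverses the roles, so that the only electrophile is the lactone carbonyl held in reach of C5, and the key step runs without acid.

Key step: step 20

## Route

Step 1
Reactants: 1 ethyl (S)-3-hydroxybutanoate
Product: 3 ethyl (2S,3S)-3-hydroxy-2-methylbutanoate, via dilithium alkoxide enolate 2 (not isolated)
Conditions: LiN(i-Pr)2 (2.2 equiv), THF, −50→−20 °C; MeI, DMPU, −78→0 °C; AcOH
Reagents that add atoms: iodomethane, CI
Why: Fráter–Seebach alkylation: the chelated dianion 2 is methylated on the face away from the C14 methyl group, which should give the anti ester and so C13; C14 is carried over from 1.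

Step 2
Reactants: 3 ethyl (2S,3S)-3-hydroxy-2-methylbutanoate
Product: 4 ethyl (2S,3S)-3-(tert-butyldimethylsilyloxy)-2-methylbutanoate
Conditions: TBSCl, imidazole, DMF, 23 °C
Reagents that add atoms: tert-butyldimethylsilyl chloride, CC(C)(C)[Si](C)(C)Cl
Why: Standard silylation of a secondary alcohol; the tert-butyldimethylsilyl ether is chosen because it has to last through hydride, organolithium, mild acid and oxidation steps.

Step 3
Reactants: 4 ethyl (2S,3S)-3-(tert-butyldimethylsilyloxy)-2-methylbutanoate
Product: 5 (2S,3S)-3-(tert-butyldimethylsilyloxy)-2-methylbutanal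
Conditions: i-Bu2AlH (1.1 equiv), CH2Cl2, −78 °C; MeOH, aq. KNaC4H4O6
Reagents that add atoms: none
Why: Partial reduction of the ester at −78 °C stops at the aluminium hemiacetal, which gives the aldehyde on work-up; 5 is used crude to avoid epimerisation at C13.

Step 4
Reactants: 5 (2S,3S)-3-(tert-butyldimethylsilyloxy)-2-methylbutanal; 6 2-(triphenylphosphoranylidene)propanal
Product: 7 (2E,4R,5S)-5-(tert-butyldimethylsilyloxy)-2,4-dimethylhex-2-enal
Conditions: toluene, 80 °C
Reagents that add atoms: none
Why: Wittig reaction with a stabilised formyl ylide, which should form C11=C12 with E geometry and reacts once because the product enal is much less electrophilic than 5.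

Step 5
Reactants: 7 (2E,4R,5S)-5-(tert-butyldimethylsilyloxy)-2,4-dimethylhex-2-enal; 8 ethyl 2-(triphenylphosphoranylidene)propanoate
Product: 9 ethyl (2E,4E,6R,7S)-7-(tert-butyldimethylsilyloxy)-2,4,6-trimethylocta-2,4-dienoate
Conditions: toluene, 80 °C
Reagents that add atoms: none
Why: Second Wittig reaction with a stabilised ylide, which should form the C9=C10 alkene with E geometry.

Step 6
Reactants: 9 ethyl (2E,4E,6R,7S)-7-(tert-butyldimethylsilyloxy)-2,4,6-trimethylocta-2,4-dienoate
Product: 10 (2E,4E,6R,7S)-7-(tert-butyldimethylsilyloxy)-2,4,6-trimethylocta-2,4-dien-1-ol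
Conditions: i-Bu2AlH (2.5 equiv), CH2Cl2, −78 °C; aq. KNaC4H4O6
Reagents that add atoms: none
Why: 1,2-Reduction of a conjugated ester to the allylic alcohol by an aluminium hydride, which leaves the diene untouched.

Step 7
Reactants: 10 (2E,4E,6R,7S)-7-(tert-butyldimethylsilyloxy)-2,4,6-trimethylocta-2,4-dien-1-ol
Product: 11 [(2S,3S)-3-[(2E,4R,5S)-5-(tert-butyldimethylsilyloxy)-4-methylhex-2-en-2-yl]-2-methyloxiran-2-yl]methanol
Conditions: Ti(Oi-Pr)4 (10 mol%), L-(+)-diethyl tartrate (12 mol%), t-BuOOH, 4 Å sieves, CH2Cl2, −20 °C
Reagents that add atoms: tert-butyl hydroperoxide, CC(C)(C)OO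
Why: Sharpless asymmetric epoxidation: only the alkene next to the coordinating hydroxyl reacts, and L-(+)-tartrate should deliver oxygen to the face that gives the (2S,3S)-epoxy alcohol, as it does with other (E)-2-methyl-3-substituted allylic alcohols; this sets C9 and C10.

Step 8
Reactants: 11 [(2S,3S)-3-[(2E,4R,5S)-5-(tert-butyldimethylsilyloxy)-4-methylhex-2-en-2-yl]-2-methyloxiran-2-yl]methanol
Product: 12 (2R,3S)-3-[(2E,4R,5S)-5-(tert-butyldimethylsilyloxy)-4-methylhex-2-en-2-yl]-2-methyloxirane-2-carbaldehyde (Ep–CHO)
Conditions: Dess–Martin periodinane, pyridine, CH2Cl2, 0→23 °C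
Reagents that add atoms: none
Why: Buffered Dess–Martin oxidation of an epoxy alcohol; the aldehyde has no α-hydrogen, so C9 cannot epimerise (its descriptor changes only through the priority rules).

Step 9
Reactants: 12 Ep–CHO; 13 (E)-4-methoxybut-3-en-2-one
Product: 15 (1E)-5-hydroxy-5-[(2S,3S)-3-[(2E,4R,5S)-5-(tert-butyldimethylsilyloxy)-4-methylhex-2-en-2-yl]-2-methyloxiran-2-yl]-1-methoxypent-1-en-3-one (both C5 epimers), via lithium enolate 14 (not isolated)
Conditions: 13, LiN(SiMe3)2, THF, −78 °C; then 12, −78 °C; AcOH
Reagents that add atoms: none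
Why: Kinetic deprotonation of the methyl ketone and aldol addition to a non-enolisable aldehyde, forming C3–C4; the new carbinol centre is removed in step 10.

Step 10
Reactants: 15 the aldol adduct of step 9
Product: 16 (4E)-5-methoxy-1-Ep-pent-4-ene-1,3-dione (Ep–CO–CH2–CO–CH=CH–OCH3, enolised)
Conditions: Dess–Martin periodinane, pyridine, CH2Cl2, 0→23 °C
Reagents that add atoms: none
Why: Dess–Martin oxidation of a β-hydroxy ketone to the 1,3-diketone, the usual precursor of a 4-pyranone.

Step 11
Reactants: 16 (4E)-5-methoxy-1-Ep-pent-4-ene-1,3-dione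
Product: 17 2-Ep-4H-pyran-4-one
Conditions: pyridinium p-toluenesulfonate (10 mol%), toluene, 50 °C
Reagents that add atoms: none
Why: Acid-catalysed addition of the enol oxygen to the β-methoxy enone and loss of methanol closes the pyranone (O2–C1); a weak acid is used because the acyl group on C9 already tempers the acid lability of the epoxide.

Step 12
Reactants: 17 2-Ep-4H-pyran-4-one
Product: 18 5-(hydroxymethyl)-2-Ep-4H-pyran-4-one
Conditions: 37% aq. CH2O (5 equiv), 1,4-diazabicyclo[2.2.2]octane (0.5 equiv), 1,4-dioxane–H2O, 23 °C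
Reagents that add atoms: formaldehyde, C=O
Why: Morita–Baylis–Hillman hydroxymethylation: the amine adds to the unsubstituted C1 (C3 is blocked by the quaternary C9), the C8a enolate takes up formaldehyde and loss of the amine restores the pyranone; benzo-fused 4-pyranones are known to react this way with reactive aldehydes.

Step 13
Reactants: 18 5-(hydroxymethyl)-2-Ep-4H-pyran-4-one
Product: 20 (4-methylidene-6-Ep-4H-pyran-3-yl)methanol, via tertiary carbinol 19 (not isolated)
Conditions: MeLi (2.4 equiv), THF, −78 °C; H2O; then pyridinium p-toluenesulfonate (5 mol%), 4 Å sieves, CH2Cl2, 0 °C; Et3N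
Reagents that add atoms: methyllithium, [Li]C
Why: 1,2-Addition of a hard methyl nucleophile to the 4-pyranone carbonyl, then dehydration of the doubly allylic carbinol 19 through its 4-methylpyrylium ion, which can only lose a proton from the new methyl group; this is the classical route to pyrylium anhydrobases.

Step 14
Reactants: 20 (4-methylidene-6-Ep-4H-pyran-3-yl)methanol
Product: 21 4-methylidene-6-Ep-4H-pyran-3-carbaldehyde
Conditions: MnO2 (activated, 20 equiv), CH2Cl2, 23 °C
Reagents that add atoms: none
Why: The hydroxymethyl group sits on the C8a=C1 double bond, so it is an allylic alcohol that MnO2 oxidises under neutral, heterogeneous conditions; the aldehyde is a vinylogous formate and is stabilised by conjugation with O2.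

Step 15
Reactants: 22 (R)-lactic acid; 23 pivalaldehyde
Product: 24 (2R,5R)-2-tert-butyl-5-methyl-1,3-dioxolan-4-one
Conditions: p-TsOH·H2O (cat.), H2SO4 (cat.), pentane, reflux, Dean–Stark; recrystallisation, −78 °C
Reagents that add atoms: none
Why: Acetalisation under thermodynamic control favours the cis dioxolanone, in which the new acetal centre is set by the lactate centre; crystallisation should remove the trans isomer.

Step 16
Reactants: 24 (2R,5R)-2-tert-butyl-5-methyl-1,3-dioxolan-4-one; 21 4-methylidene-6-Ep-4H-pyran-3-carbaldehyde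
Product: 26 (2R,5S)-2-tert-butyl-5-[hydroxy(4-methylidene-6-Ep-4H-pyran-3-yl)methyl]-5-methyl-1,3-dioxolan-4-one (both C8 epimers), via lithium enolate 25 (not isolated)
Conditions: LiN(i-Pr)2, THF, −78 °C; then 21, −78 °C; AcOH, −78 °C
Reagents that add atoms: none
Why: Aldol addition with self-regeneration of the stereocentre: 25 is attacked on the face away from the tert-butyl group, so C8 takes the place of the lactate hydrogen with retention and C7 is set (S in 33). C8 is expected as a mixture leaning to the unwanted epimer, which does not matter because steps 17 and 18 reset it; the cold acidic quench prevents acyl transfer to the aldolate oxygen.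

Step 17
Reactants: 26 the C8-epimeric aldol adducts of step 16
Product: 27 (2R,5S)-2-tert-butyl-5-methyl-5-[(4-methylidene-6-Ep-4H-pyran-3-yl)carbonyl]-1,3-dioxolan-4-one
Conditions: Dess–Martin periodinane, pyridine, CH2Cl2, 0 °C
Reagents that add atoms: none
Why: Buffered Dess–Martin oxidation takes both C8 epimers to one ketone; C7 is quaternary and cannot epimerise, and 27 is a push–pull vinylogous ester.

Step 18
Reactants: 27 the C8 ketone of step 17
Product: 28 (2R,5S)-2-tert-butyl-5-[(R)-hydroxy(4-methylidene-6-Ep-4H-pyran-3-yl)methyl]-5-methyl-1,3-dioxolan-4-one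
Conditions: NaBH4, THF–MeOH (4:1), −78→−40 °C; pH 7 buffer
Reagents that add atoms: none
Why: Non-chelating hydride reduction: with the C8=O dipole opposed to the C7–O bond (Cornforth; the polar Felkin–Anh model gives the same sense), hydride should enter past the C7 methyl, away from the dioxolanone ring, placing O8 syn to O7 in the extended chain, which is the 8R (trans) arrangement; a lactone is not reduced under these conditions.

Step 19
Reactants: 28 the (8R)-alcohol of step 18
Product: 29 (2R,5S)-2-tert-butyl-5-methyl-5-[(R)-(4-methylidene-6-Ep-4H-pyran-3-yl)(triethylsilyloxy)methyl]-1,3-dioxolan-4-one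
Conditions: Et3SiOTf, 2,6-lutidine, CH2Cl2, −78 °C
Reagents that add atoms: triethylsilyl trifluoromethanesulfonate, CC[Si](CC)(CC)OS(=O)(=O)C(F)(F)F
Why: Silyl triflate with a hindered base silylates the hindered hydroxyl at −78 °C, where the epoxide and the base-buffered methylenepyran should not react; the silyl ether removes O8 as an acyl acceptor.

Step 20
Reactants: 29 the silylated dioxolanone of step 19
Product: 32 (7S,8R)-7-hydroxy-7-methyl-3-Ep-8-(triethylsilyloxy)-7,8-dihydro-6H-isochromen-6-one, via pyrylium tetrahedral adduct 30 (not isolated), via pyrylium C7 alkoxide 31 (not isolated)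
Conditions: LiCl (3 equiv), i-Pr2NEt (2 equiv), MeCN, 23→60 °C
Reagents that add atoms: none
Why: Proposed new method: the exocyclic C5 of the cross-conjugated trienol ether 29 is the carbon terminus of two enol ether arms and attacks the acylal-type lactone carbonyl C6, activated by Li+, to give the pyrylium alkoxide 30; this expels the hemiacetal oxygen, which sheds 23 to leave the C7 alkoxide 31, and the amine moves the now acidic C5 proton to that oxygen, giving the neutral dienone 32. The closest known reactions are the C-acylation of 4-methylene-4H-pyrans (pyrylium anhydrobases) at the exocyclic carbon by acid chlorides and anhydrides, and the ring-opening acyl transfer of 2-tert-butyl-1,3-dioxolan-4-ones to heteroatom nucleophiles with loss of pivalaldehyde. Ring A (C5, C4a, C8a, C8, C7, C6) closes in a 6-exo-trig mode, C5 adding to a carbonyl whose oxygen lies outside the new ring. No stereocentre is created: C6 becomes trigonal again, C7 keeps its configuration because its C–O bond is never broken, and C8 is a spectator. The step needs C-acylation and not O-acylation, which the silyl ether on O8 secures, and it needs C5 to react, which the tether secures because only C5 reaches C6 through a six-membered transition state. The medium contains no protic or strong Lewis acid, so the allylic epoxide and the methylenepyran should survive, and aromatisation on attack together with the irreversible loss of 23 drives the reaction.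

Step 21
Reactants: 32 the silylated azaphilone of step 20
Product: 33 (7S,8R)-7,8-dihydroxy-3-[(2R,3S)-3-[(2E,4R,5S)-5-hydroxy-4-methylhex-2-en-2-yl]-2-methyloxiran-2-yl]-7-methyl-7,8-dihydro-6H-isochromen-6-one (pestaphilone D)
Conditions: Bu4NF, AcOH (1:1), THF, 0→23 °C
Reagents that add atoms: none
Why: Fluoride cleaves both silyl ethers; buffering with acetic acid keeps the medium near neutral, so that the α-ketol, the nucleophile-sensitive pyran and the epoxide are exposed neither to alkoxide nor to strong acid.

## Compound list

1 | ethyl (S)-3-hydroxybutanoate | C[C@H](O)CC(=O)OCC | starting material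
2 | dilithium alkoxide enolate of 1 | [Li+].[Li+].C[C@H]([O-])/C=C(\[O-])OCC | intermediate (not isolated)
3 | ethyl (2S,3S)-3-hydroxy-2-methylbutanoate | C[C@H](O)[C@H](C)C(=O)OCC | intermediate
4 | ethyl (2S,3S)-3-(tert-butyldimethylsilyloxy)-2-methylbutanoate | C[C@H](O[Si](C)(C)C(C)(C)C)[C@H](C)C(=O)OCC | intermediate
5 | (2S,3S)-3-(tert-butyldimethylsilyloxy)-2-methylbutanal | C[C@H](O[Si](C)(C)C(C)(C)C)[C@H](C)C=O | intermediate
6 | 2-(triphenylphosphoranylidene)propanal | CC(C=O)=P(c1ccccc1)(c1ccccc1)c1ccccc1 | starting material
7 | (2E,4R,5S)-5-(tert-butyldimethylsilyloxy)-2,4-dimethylhex-2-enal | C[C@H](O[Si](C)(C)C(C)(C)C)[C@H](C)/C=C(\C)C=O | intermediate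
8 | ethyl 2-(triphenylphosphoranylidene)propanoate | CCOC(=O)C(C)=P(c1ccccc1)(c1ccccc1)c1ccccc1 | starting material
9 | ethyl (2E,4E,6R,7S)-7-(tert-butyldimethylsilyloxy)-2,4,6-trimethylocta-2,4-dienoate | CCOC(=O)/C(C)=C/C(C)=C/[C@@H](C)[C@H](C)O[Si](C)(C)C(C)(C)C | intermediate
10 | (2E,4E,6R,7S)-7-(tert-butyldimethylsilyloxy)-2,4,6-trimethylocta-2,4-dien-1-ol | OC/C(C)=C/C(C)=C/[C@@H](C)[C@H](C)O[Si](C)(C)C(C)(C)C | intermediate
11 | [(2S,3S)-3-[(2E,4R,5S)-5-(tert-butyldimethylsilyloxy)-4-methylhex-2-en-2-yl]-2-methyloxiran-2-yl]methanol | C/C(=C\[C@@H](C)[C@H](C)O[Si](C)(C)C(C)(C)C)[C@@H]1O[C@@]1(C)CO | intermediate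
12 | (2R,3S)-3-[(2E,4R,5S)-5-(tert-butyldimethylsilyloxy)-4-methylhex-2-en-2-yl]-2-methyloxirane-2-carbaldehyde | C/C(=C\[C@@H](C)[C@H](C)O[Si](C)(C)C(C)(C)C)[C@@H]1O[C@@]1(C)C=O | intermediate
13 | (E)-4-methoxybut-3-en-2-one | CO/C=C/C(C)=O | starting material
14 | lithium enolate of 13 | [Li+].[O-]C(=C)/C=C/OC | intermediate (not isolated)
15 | (1E)-5-hydroxy-5-[(2S,3S)-3-[(2E,4R,5S)-5-(tert-butyldimethylsilyloxy)-4-methylhex-2-en-2-yl]-2-methyloxiran-2-yl]-1-methoxypent-1-en-3-one, both C5 epimers | C/C(=C\[C@@H](C)[C@H](C)O[Si](C)(C)C(C)(C)C)[C@@H]1O[C@@]1(C)C(O)CC(=O)/C=C/OC | intermediate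
16 | (4E)-5-methoxy-1-Ep-pent-4-ene-1,3-dione | C/C(=C\[C@@H](C)[C@H](C)O[Si](C)(C)C(C)(C)C)[C@@H]1O[C@@]1(C)C(=O)CC(=O)/C=C/OC | intermediate
17 | 2-Ep-4H-pyran-4-one | C/C(=C\[C@@H](C)[C@H](C)O[Si](C)(C)C(C)(C)C)[C@@H]1O[C@@]1(C)C1=CC(=O)C=CO1 | intermediate
18 | 5-(hydroxymethyl)-2-Ep-4H-pyran-4-one | C/C(=C\[C@@H](C)[C@H](C)O[Si](C)(C)C(C)(C)C)[C@@H]1O[C@@]1(C)C1=CC(=O)C(CO)=CO1 | intermediate
19 | 3-(hydroxymethyl)-4-methyl-6-Ep-4H-pyran-4-ol, both C4a epimers | C/C(=C\[C@@H](C)[C@H](C)O[Si](C)(C)C(C)(C)C)[C@@H]1O[C@@]1(C)C1=CC(C)(O)C(CO)=CO1 | intermediate (not isolated)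
20 | (4-methylidene-6-Ep-4H-pyran-3-yl)methanol | C/C(=C\[C@@H](C)[C@H](C)O[Si](C)(C)C(C)(C)C)[C@@H]1O[C@@]1(C)C1=CC(=C)C(CO)=CO1 | intermediate
21 | 4-methylidene-6-Ep-4H-pyran-3-carbaldehyde | C/C(=C\[C@@H](C)[C@H](C)O[Si](C)(C)C(C)(C)C)[C@@H]1O[C@@]1(C)C1=CC(=C)C(C=O)=CO1 | intermediate
22 | (R)-lactic acid | C[C@@H](O)C(=O)O | starting material
23 | pivalaldehyde | CC(C)(C)C=O | starting material
24 | (2R,5R)-2-tert-butyl-5-methyl-1,3-dioxolan-4-one | C[C@H]1O[C@@H](C(C)(C)C)OC1=O | intermediate
25 | lithium (2R)-2-tert-butyl-5-methyl-1,3-dioxol-4-olate | [Li+].CC1=C([O-])O[C@H](C(C)(C)C)O1 | intermediate (not isolated)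
26 | (2R,5S)-2-tert-butyl-5-[hydroxy(4-methylidene-6-Ep-4H-pyran-3-yl)methyl]-5-methyl-1,3-dioxolan-4-one, both C8 epimers | C/C(=C\[C@@H](C)[C@H](C)O[Si](C)(C)C(C)(C)C)[C@@H]1O[C@@]1(C)C1=CC(=C)C(=CO1)C(O)[C@]2(C)O[C@@H](C(C)(C)C)OC2=O | intermediate
27 | (2R,5S)-2-tert-butyl-5-methyl-5-[(4-methylidene-6-Ep-4H-pyran-3-yl)carbonyl]-1,3-dioxolan-4-one | C/C(=C\[C@@H](C)[C@H](C)O[Si](C)(C)C(C)(C)C)[C@@H]1O[C@@]1(C)C1=CC(=C)C(=CO1)C(=O)[C@]2(C)O[C@@H](C(C)(C)C)OC2=O | intermediate
28 | (2R,5S)-2-tert-butyl-5-[(R)-hydroxy(4-methylidene-6-Ep-4H-pyran-3-yl)methyl]-5-methyl-1,3-dioxolan-4-one | C/C(=C\[C@@H](C)[C@H](C)O[Si](C)(C)C(C)(C)C)[C@@H]1O[C@@]1(C)C1=CC(=C)C(=CO1)[C@@H](O)[C@]2(C)O[C@@H](C(C)(C)C)OC2=O | intermediate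
29 | (2R,5S)-2-tert-butyl-5-methyl-5-[(R)-(4-methylidene-6-Ep-4H-pyran-3-yl)(triethylsilyloxy)methyl]-1,3-dioxolan-4-one | C/C(=C\[C@@H](C)[C@H](C)O[Si](C)(C)C(C)(C)C)[C@@H]1O[C@@]1(C)C1=CC(=C)C(=CO1)[C@@H](O[Si](CC)(CC)CC)[C@]2(C)O[C@@H](C(C)(C)C)OC2=O | intermediate
30 | zwitterion after C5–C6 bond formation: 2-benzopyrylium ring, dioxolane still fused at C6–C7, alkoxide on C6 | C/C(=C\[C@@H](C)[C@H](C)O[Si](C)(C)C(C)(C)C)[C@@H]1O[C@@]1(C)c1cc2C[C@@]3([O-])O[C@H](C(C)(C)C)O[C@@]3(C)[C@H](O[Si](CC)(CC)CC)c2c[o+]1 | intermediate (not isolated)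
31 | zwitterion after loss of 23: 6-oxo-5,6,7,8-tetrahydro-2-benzopyrylium with C7 alkoxide | C/C(=C\[C@@H](C)[C@H](C)O[Si](C)(C)C(C)(C)C)[C@@H]1O[C@@]1(C)c1cc2CC(=O)[C@@](C)([O-])[C@H](O[Si](CC)(CC)CC)c2c[o+]1 | intermediate (not isolated)
32 | (7S,8R)-7-hydroxy-7-methyl-3-Ep-8-(triethylsilyloxy)-7,8-dihydro-6H-isochromen-6-one | C/C(=C\[C@@H](C)[C@H](C)O[Si](C)(C)C(C)(C)C)[C@@H]1O[C@@]1(C)C1=CC2=CC(=O)[C@@](C)(O)[C@H](O[Si](CC)(CC)CC)C2=CO1 | intermediate
33 | pestaphilone D, (7S,8R)-7,8-dihydroxy-3-[(2R,3S)-3-[(2E,4R,5S)-5-hydroxy-4-methylhex-2-en-2-yl]-2-methyloxiran-2-yl]-7-methyl-7,8-dihydro-6H-isochromen-6-one | C/C(=C\[C@@H](C)[C@H](C)O)[C@@H]1O[C@@]1(C)C1=CC2=CC(=O)[C@@](C)(O)[C@H](O)C2=CO1 | target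

## Step count and least certain steps

Total: 21 steps. Longest linear sequence: 20 steps (steps 1 to 14 and 16 to 21, from 1); step 15 is a one-step branch.

Step 20 (key step). The neutral carbon nucleophile may be too weak for a lactone carbonyl next to the quaternary C7, so that on heating the methylenepyran oligomerises, or the silyl group is lost and acyl transfer to O8 takes over. Fallback with known reactions: from 29, the dioxolanone is hydrolysed with LiOH in aqueous THF to (2S,3R)-2-hydroxy-2-methyl-3-(4-methylidene-6-Ep-4H-pyran-3-yl)-3-(triethylsilyloxy)propanoic acid F1. The acid is activated with 2-chloro-1-methylpyridinium iodide and Et3N as the 2-acyloxy-1-methylpyridinium salt F2, a much stronger acyl donor, which should acylate C5 as acid chlorides and anhydrides acylate methylenepyrans. The route is rejoined at 32.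

Step 12. The amine may add to C1 reversibly without a productive aldol, because a vinylogous ester is a poor acceptor, and hydroxide may open the pyranone ring instead. Fallback: from 17, iodination at C8a with I2 and pyridine gives 5-iodo-2-Ep-4H-pyran-4-one F3. Iodine–magnesium exchange with i-PrMgCl·LiCl at −40 °C gives the pyranonyl Grignard reagent F4, which is trapped with monomeric formaldehyde. The route is rejoined at 18.

Step 13. During the acid-catalysed dehydration the methylenepyran may couple with its own pyrylium ion, or the epoxide may open. The methylenepyrans 20 to 29 stay sensitive to acid, so all chromatography would use amine-treated supports. Fallback: from 18, Me3SiCH2Li adds to the pyranone carbonyl to give 3-(hydroxymethyl)-6-Ep-4-[(trimethylsilyl)methyl]-4H-pyran-4-ol F5. Peterson elimination with KN(SiMe3)2 then forms the exocyclic alkene under basic conditions, with no free pyrylium ion. The route is rejoined at 20.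

Step 18. Facial selectivity may be poor or reversed, for instance through chelation of the cation between the C8 oxygen and O7, or if the lactone carbonyl and not the C7–O bond takes the antiperiplanar position; hydride may also attack the dioxolanone. The two C8 epimers should be separable and the wrong one can be returned to 27 by step 17. Fallback that changes the source of control: from 27, the ring closure of step 20 is applied to the ketone (no O-acyl transfer is possible) to give (7R)-7-hydroxy-7-methyl-3-Ep-6H-isochromene-6,8(7H)-dione F6. The free C7 hydroxyl then binds Me4NBH(OAc)3 and delivers hydride to C8 on its own face, at the more reactive of the two ring carbonyls, giving the trans-diol (7S,8R)-7,8-dihydroxy-7-methyl-3-Ep-7,8-dihydro-6H-isochromen-6-one F7. Bu4NF with AcOH removes the remaining silyl group, and the route is rejoined at 33.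

## Further compounds

F1 | step 20 | (2S,3R)-2-hydroxy-2-methyl-3-(4-methylidene-6-Ep-4H-pyran-3-yl)-3-(triethylsilyloxy)propanoic acid | C/C(=C\[C@@H](C)[C@H](C)O[Si](C)(C)C(C)(C)C)[C@@H]1O[C@@]1(C)C1=CC(=C)C(=CO1)[C@@H](O[Si](CC)(CC)CC)[C@](C)(O)C(=O)O
F2 | step 20 | 2-acyloxy-1-methylpyridinium iodide of F1 | C/C(=C\[C@@H](C)[C@H](C)O[Si](C)(C)C(C)(C)C)[C@@H]1O[C@@]1(C)C1=CC(=C)C(=CO1)[C@@H](O[Si](CC)(CC)CC)[C@](C)(O)C(=O)Oc1cccc[n+]1C.[I-]
F3 | step 12 | 5-iodo-2-Ep-4H-pyran-4-one | C/C(=C\[C@@H](C)[C@H](C)O[Si](C)(C)C(C)(C)C)[C@@H]1O[C@@]1(C)C1=CC(=O)C(I)=CO1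
F4 | step 12 | chloro(4-oxo-6-Ep-4H-pyran-3-yl)magnesium | C/C(=C\[C@@H](C)[C@H](C)O[Si](C)(C)C(C)(C)C)[C@@H]1O[C@@]1(C)C1=CC(=O)C([Mg]Cl)=CO1
F5 | step 13 | 3-(hydroxymethyl)-6-Ep-4-[(trimethylsilyl)methyl]-4H-pyran-4-ol | C/C(=C\[C@@H](C)[C@H](C)O[Si](C)(C)C(C)(C)C)[C@@H]1O[C@@]1(C)C1=CC(O)(C[Si](C)(C)C)C(CO)=CO1
F6 | step 18 | (7R)-7-hydroxy-7-methyl-3-Ep-6H-isochromene-6,8(7H)-dione | C/C(=C\[C@@H](C)[C@H](C)O[Si](C)(C)C(C)(C)C)[C@@H]1O[C@@]1(C)C1=CC2=CC(=O)[C@@](C)(O)C(=O)C2=CO1
F7 | step 18 | (7S,8R)-7,8-dihydroxy-7-methyl-3-Ep-7,8-dihydro-6H-isochromen-6-one | C/C(=C\[C@@H](C)[C@H](C)O[Si](C)(C)C(C)(C)C)[C@@H]1O[C@@]1(C)C1=CC2=CC(=O)[C@@](C)(O)[C@H](O)C2=CO1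
A1 | alternative 1 | (7R)-7-hydroxy-3-[(2R,3S)-3-[(2E,4R,5S)-5-hydroxy-4-methylhex-2-en-2-yl]-2-methyloxiran-2-yl]-7-methyl-6H-isochromene-6,8(7H)-dione | C/C(=C\[C@@H](C)[C@H](C)O)[C@@H]1O[C@@]1(C)C1=CC2=CC(=O)[C@@](C)(O)C(=O)C2=CO1
A2 | alternative 1 | 2,4-dihydroxy-6-{2-[(2R,3S)-3-[(2E,4R,5S)-5-hydroxy-4-methylhex-2-en-2-yl]-2-methyloxiran-2-yl]-2-oxoethyl}-3-methylbenzaldehyde | C/C(=C\[C@@H](C)[C@H](C)O)[C@@H]1O[C@@]1(C)C(=O)Cc1cc(O)c(C)c(O)c1C=O
A3 | alternative 2 | (7S,8R)-8-hydroxy-7-methyl-3-Ep-7-(triethylsilyloxy)-7,8-dihydro-6H-isochromen-6-one | C/C(=C\[C@@H](C)[C@H](C)O[Si](C)(C)C(C)(C)C)[C@@H]1O[C@@]1(C)C1=CC2=CC(=O)[C@@](C)(O[Si](CC)(CC)CC)[C@H](O)C2=CO1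
A4 | alternative 2 | (2S)-2-methyl-3-oxo-4-(2-Ep-4H-pyran-4-ylidene)-2-(triethylsilyloxy)butanal, acyl group on the side of C8a | C/C(=C\[C@@H](C)[C@H](C)O[Si](C)(C)C(C)(C)C)[C@@H]1O[C@@]1(C)C1=C/C(=C/C(=O)[C@@](C)(O[Si](CC)(CC)CC)C=O)C=CO1
A5 | alternative 3 | (7S,8R)-7-methyl-3-Ep-7,8-bis(triethylsilyloxy)-7,8-dihydro-6H-isochromen-6-one | C/C(=C\[C@@H](C)[C@H](C)O[Si](C)(C)C(C)(C)C)[C@@H]1O[C@@]1(C)C1=CC2=CC(=O)[C@@](C)(O[Si](CC)(CC)CC)[C@H](O[Si](CC)(CC)CC)C2=CO1
A6 | alternative 3 | 5-[(1R,2S)-2-methyl-3-oxo-1,2-bis(triethylsilyloxy)butyl]-2-Ep-4H-pyran-4-one | C/C(=C\[C@@H](C)[C@H](C)O[Si](C)(C)C(C)(C)C)[C@@H]1O[C@@]1(C)C1=CC(=O)C(=CO1)[C@@H](O[Si](CC)(CC)CC)[C@](C)(O[Si](CC)(CC)CC)C(C)=O
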